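**Retrosynthetic overview**
- The depside ester between the ring A carbonyl and the C3' oxygen of ring B is cut last. This gives benzyl-protected 2,4-dihydroxy-6-propylbenzoic acid (ring A) and a ring B phenol with only the C3'–OH free.
- The strategy rests on ring B (C1' CO2H, C2' OMe, C3' O-ester, C4' OH, C5' H, C6' propyl): the carboxyl at C1' and the propyl at C6' sit on adjacent carbons next to the C2' methoxy group. This is the pattern left when a C1'–C6' aryne flanked by methoxy takes up a carbon nucleophile at C6' and an electrophile at C1'.
- Both C–C bonds are therefore made in one pot from a fluoroarene that already carries the three differentiated oxygens (OMe, OMOM, OTIPS), using propylmagnesium chloride and CO2.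
- The fluoroarene comes from 4-fluoro-2-methoxyphenol by ortho-formylation, MOM protection, Baeyer–Villiger oxidation and silylation. Ring A acid comes from 5-propylresorcinol by formylation, benzylation and oxidation.
- No ring is formed; both benzene rings are purchased. Order: ring B is elaborated, ring A acid is made separately, the two are esterified, and one hydrogenolysis removes all benzyl groups.

Key step: step 5

Remark: the C4' oxygen is carried through the aryne step as a triisopropylsilyl ether and is exchanged for a benzyl ether in the esterification pot (step 6). A silyl group next to the free C3' phenol could migrate during acylation, and a late fluoride desilylation next to the finished aryl ester could trigger acyl migration; the benzyl ether leaves with the other benzyl groups under neutral hydrogenolysis.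

**Step 1**
Reactants: 1 4-fluoro-2-methoxyphenol
Product: 2 5-fluoro-2-hydroxy-3-methoxybenzaldehyde
Conditions: MgCl2, Et3N, (CH2O)n, MeCN, reflux; then 1 M HCl
Reagents that add atoms: paraformaldehyde (formaldehyde), C=O
Why: Magnesium-phenoxide-directed ortho-formylation (Casnati–Skattebøl reaction) should deliver formaldehyde to the only free ortho position, the para position being blocked by fluorine, and a second formaldehyde oxidises the hydroxymethyl stage to the aldehyde.

**Step 2**
Reactants: 2 5-fluoro-2-hydroxy-3-methoxybenzaldehyde
Product: 3 5-fluoro-3-methoxy-2-(methoxymethoxy)benzaldehyde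
Conditions: MOMCl, iPr2NEt, CH2Cl2, 0 °C → rt
Reagents that add atoms: chloromethyl methyl ether, COCCl
Why: O-alkylation of the phenol with MOMCl (Williamson-type acetal protection) should give a base-stable, organolithium-stable group on the future C3' oxygen.

**Step 3**
Reactants: 3 5-fluoro-3-methoxy-2-(methoxymethoxy)benzaldehyde
Product: 5 5-fluoro-3-methoxy-2-(methoxymethoxy)phenol, via aryl formate 4 (not isolated)
Conditions: mCPBA, CH2Cl2, 0 °C → rt; aq. NaHCO3 wash; then K2CO3 (cat.), MeOH, rt
Reagents that add atoms: mCPBA, OOC(=O)c1cccc(Cl)c1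
Why: In this Baeyer–Villiger (Dakin-type) oxidation the electron-rich aryl group bearing an ortho alkoxy substituent should migrate in preference to hydrogen, and the resulting formate is cleaved by mild methanolysis.

**Step 4**
Reactants: 5 5-fluoro-3-methoxy-2-(methoxymethoxy)phenol
Product: 6 5-fluoro-1-methoxy-2-(methoxymethoxy)-3-(triisopropylsilyloxy)benzene
Conditions: TIPSCl, imidazole, DMF, rt → 40 °C
Reagents that add atoms: triisopropylsilyl chloride, CC(C)[Si](Cl)(C(C)C)C(C)C
Why: Imidazole-promoted silylation of the phenol should install a bulky, non-coordinating, organolithium-stable ether on the future C4' oxygen.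

**Step 5**
Reactants: 6 5-fluoro-1-methoxy-2-(methoxymethoxy)-3-(triisopropylsilyloxy)benzene; 7 propylmagnesium chloride; 8 carbon dioxide
Product: 12 2-methoxy-3-(methoxymethoxy)-6-propyl-4-(triisopropylsilyloxy)benzoic acid, via aryllithium 9 (not isolated), via aryne 10 (not isolated), via arylmagnesium chloride 11 (not isolated)
Conditions: s-BuLi, THF, −78 °C; then n-PrMgCl (3 equiv), −78 °C → rt; then CO2 (g), 0 °C; cold 0.5 M HCl to pH 3
Reagents that add atoms: propylmagnesium chloride, CCC[Mg]Cl; carbon dioxide, O=C=O
Why: sec-Butyllithium should remove the C1'–H, the most acidic ring proton because it lies between fluorine and the lithium-coordinating methoxy group, whereas the C5'–H on the other side of fluorine is screened by the non-coordinating triisopropylsilyl ether. On warming in the presence of propylmagnesium chloride the ortho-fluoroaryl metal loses metal fluoride to give the C1'–C6' aryne 10, a 3-methoxybenzyne. The Grignard reagent adds across the strained triple bond (carbomagnesiation) with propyl going to C6', the carbon distal to the inductively withdrawing C2' methoxy group, so that the new carbon–magnesium bond sits at C1' next to that oxygen. Carbon dioxide then carboxylates arylmagnesium 11 at C1'. The closest known reaction type is the three-component coupling of fluoroarene-derived 3-alkoxybenzynes with Grignard reagents and electrophiles; no ring closes and no stereocentre is formed. The step needs site-selective lithiation and regioselective aryne addition, secured respectively by the methoxy/silyl ether contrast on the two sides of fluorine and by the polarisation of the aryne by the C2' methoxy group.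

**Step 6**
Reactants: 12 2-methoxy-3-(methoxymethoxy)-6-propyl-4-(triisopropylsilyloxy)benzoic acid
Product: 14 benzyl 4-(benzyloxy)-2-methoxy-3-(methoxymethoxy)-6-propylbenzoate, via silyl ether benzyl ester 13 (not isolated)
Conditions: BnBr (3 equiv), K2CO3, DMF, rt; then CsF, 40 °C
Reagents that add atoms: benzyl bromide, BrCc1ccccc1
Why: Carboxylate SN2 alkylation is insensitive to the two ortho substituents of the acid, and fluoride-triggered desilylation with in situ Williamson benzylation of the released C4' phenoxide should swap the silyl ether for a benzyl ether in the same pot.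

**Step 7**
Reactants: 14 benzyl 4-(benzyloxy)-2-methoxy-3-(methoxymethoxy)-6-propylbenzoate
Product: 15 benzyl 4-(benzyloxy)-3-hydroxy-2-methoxy-6-propylbenzoate
Conditions: conc. HCl (cat.), MeOH/THF, 40 °C
Reagents that add atoms: none
Why: Acid-catalysed acetal exchange with methanol should free only the C3' phenol, since the benzyl ether, methyl ether and doubly ortho-substituted benzyl ester are inert to dilute methanolic HCl and the methoxymethyl cation is trapped by solvent.

**Step 8**
Reactants: 16 5-propylbenzene-1,3-diol (5-propylresorcinol)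
Product: 18 2,4-dihydroxy-6-propylbenzaldehyde, via iminium chloride 17 (not isolated)
Conditions: POCl3, DMF, 0 °C → rt; then H2O, 50 °C
Reagents that add atoms: N,N-dimethylformamide, CN(C)C=O; water, O
Why: Vilsmeier–Haack formylation of a 5-alkylresorcinol should occur at C4 (ortho to one hydroxyl, para to the other), and hydrolysis of the iminium salt gives the aldehyde.

**Step 9**
Reactants: 18 2,4-dihydroxy-6-propylbenzaldehyde
Product: 19 2,4-bis(benzyloxy)-6-propylbenzaldehyde
Conditions: BnBr, K2CO3, DMF, 60 °C
Reagents that add atoms: benzyl bromide, BrCc1ccccc1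
Why: Williamson etherification in warm DMF should benzylate both phenols, including the hydrogen-bonded one ortho to the aldehyde.

**Step 10**
Reactants: 19 2,4-bis(benzyloxy)-6-propylbenzaldehyde
Product: 20 2,4-bis(benzyloxy)-6-propylbenzoic acid
Conditions: NaClO2, NaH2PO4, 2-methyl-2-butene, t-BuOH/THF/H2O, rt
Reagents that add atoms: sodium chlorite, [Na+].[O-]Cl=O
Why: Pinnick oxidation should convert the hindered aldehyde into the acid without touching the benzyl ethers, the alkene scavenging hypochlorous acid before it chlorinates the electron-rich ring.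

**Step 11**
Reactants: 20 2,4-bis(benzyloxy)-6-propylbenzoic acid; 15 benzyl 4-(benzyloxy)-3-hydroxy-2-methoxy-6-propylbenzoate
Product: 22 benzyl 4-(benzyloxy)-3-{[2,4-bis(benzyloxy)-6-propylbenzoyl]oxy}-2-methoxy-6-propylbenzoate, via mixed trifluoroacetic anhydride 21 (not isolated)
Conditions: TFAA, toluene, 0 °C → rt
Reagents that add atoms: none
Why: In this trifluoroacetic anhydride-mediated esterification the mixed anhydride of the 2,6-disubstituted, electron-rich acid ionises to a slim linear acylium ion that should acylate even a phenol oxygen flanked on both sides, the usual way to join two hindered depside halves.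

**Step 12**
Reactants: 22 benzyl 4-(benzyloxy)-3-{[2,4-bis(benzyloxy)-6-propylbenzoyl]oxy}-2-methoxy-6-propylbenzoate
Product: 23 3-[(2,4-dihydroxy-6-propylbenzoyl)oxy]-4-hydroxy-2-methoxy-6-propylbenzoic acid (target)
Conditions: H2 (1 atm), 10% Pd/C, EtOAc, rt
Reagents that add atoms: none
Why: Catalytic hydrogenolysis should cleave the three benzyl ethers and the benzyl ester under neutral conditions, leaving the aryl ester, the methyl ether and both arenes intact and exposing no phenoxide that could trigger acyl migration.

**Compound list**
1 | 4-fluoro-2-methoxyphenol | COc1cc(F)ccc1O | starting material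
2 | 5-fluoro-2-hydroxy-3-methoxybenzaldehyde | COc1cc(F)cc(C=O)c1O | intermediate
3 | 5-fluoro-3-methoxy-2-(methoxymethoxy)benzaldehyde | COCOc1c(OC)cc(F)cc1C=O | intermediate
4 | 5-fluoro-3-methoxy-2-(methoxymethoxy)phenyl formate | COCOc1c(OC)cc(F)cc1OC=O | intermediate
5 | 5-fluoro-3-methoxy-2-(methoxymethoxy)phenol | COCOc1c(OC)cc(F)cc1O | intermediate
6 | 5-fluoro-1-methoxy-2-(methoxymethoxy)-3-(triisopropylsilyloxy)benzene | COCOc1c(OC)cc(F)cc1O[Si](C(C)C)(C(C)C)C(C)C | intermediate
7 | propylmagnesium chloride | CCC[Mg]Cl | starting material
8 | carbon dioxide | O=C=O | starting material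
9 | [6-fluoro-2-methoxy-3-(methoxymethoxy)-4-(triisopropylsilyloxy)phenyl]lithium | COCOc1c(OC)c([Li])c(F)cc1O[Si](C(C)C)(C(C)C)C(C)C | intermediate
10 | 3-methoxy-4-(methoxymethoxy)-5-(triisopropylsilyloxy)benzyne | COC1=C(OCOC)C(O[Si](C(C)C)(C(C)C)C(C)C)=CC#C1 | intermediate
11 | [2-methoxy-3-(methoxymethoxy)-6-propyl-4-(triisopropylsilyloxy)phenyl]magnesium chloride | CCCc1cc(O[Si](C(C)C)(C(C)C)C(C)C)c(OCOC)c(OC)c1[Mg]Cl | intermediate
12 | 2-methoxy-3-(methoxymethoxy)-6-propyl-4-(triisopropylsilyloxy)benzoic acid | CCCc1cc(O[Si](C(C)C)(C(C)C)C(C)C)c(OCOC)c(OC)c1C(=O)O | intermediate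
13 | benzyl 2-methoxy-3-(methoxymethoxy)-6-propyl-4-(triisopropylsilyloxy)benzoate | CCCc1cc(O[Si](C(C)C)(C(C)C)C(C)C)c(OCOC)c(OC)c1C(=O)OCc1ccccc1 | intermediate
14 | benzyl 4-(benzyloxy)-2-methoxy-3-(methoxymethoxy)-6-propylbenzoate | CCCc1cc(OCc2ccccc2)c(OCOC)c(OC)c1C(=O)OCc1ccccc1 | intermediate
15 | benzyl 4-(benzyloxy)-3-hydroxy-2-methoxy-6-propylbenzoate | CCCc1cc(OCc2ccccc2)c(O)c(OC)c1C(=O)OCc1ccccc1 | intermediate
16 | 5-propylbenzene-1,3-diol (5-propylresorcinol) | CCCc1cc(O)cc(O)c1 | starting material
17 | N-[(2,4-dihydroxy-6-propylphenyl)methylidene]-N-methylmethanaminium chloride | CCCc1cc(O)cc(O)c1C=[N+](C)C.[Cl-] | intermediate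
18 | 2,4-dihydroxy-6-propylbenzaldehyde | CCCc1cc(O)cc(O)c1C=O | intermediate
19 | 2,4-bis(benzyloxy)-6-propylbenzaldehyde | CCCc1cc(OCc2ccccc2)cc(OCc2ccccc2)c1C=O | intermediate
20 | 2,4-bis(benzyloxy)-6-propylbenzoic acid | CCCc1cc(OCc2ccccc2)cc(OCc2ccccc2)c1C(=O)O | intermediate
21 | 2,4-bis(benzyloxy)-6-propylbenzoic trifluoroacetic anhydride | CCCc1cc(OCc2ccccc2)cc(OCc2ccccc2)c1C(=O)OC(=O)C(F)(F)F | intermediate
22 | benzyl 4-(benzyloxy)-3-{[2,4-bis(benzyloxy)-6-propylbenzoyl]oxy}-2-methoxy-6-propylbenzoate | CCCc1cc(OCc2ccccc2)cc(OCc2ccccc2)c1C(=O)Oc1c(OCc2ccccc2)cc(CCC)c(C(=O)OCc2ccccc2)c1OC | intermediate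
23 | 3-[(2,4-dihydroxy-6-propylbenzoyl)oxy]-4-hydroxy-2-methoxy-6-propylbenzoic acid | CCCc1cc(O)cc(O)c1C(=O)Oc1c(O)cc(CCC)c(C(=O)O)c1OC | target

**Step count**
Total: 12 steps. Longest linear sequence: 9 steps (steps 1–7, 11, 12 from 4-fluoro-2-methoxyphenol); the ring A branch is steps 8–10.

**Steps most likely to fail**

1. Step 5. Lithiation may partly occur on the silyl ether side of fluorine, the aryne may be consumed by the aryllithium before the Grignard reagent adds, or the hindered arylmagnesium may be protonated instead of carboxylated. Fallback, setting out from 6 and returning at 12: the lithiation is kept but the aryne is avoided. Aryllithium 9 is quenched with CO2 at −78 °C, before fluoride is lost, which should give 6-fluoro-2-methoxy-3-(methoxymethoxy)-4-(triisopropylsilyloxy)benzoic acid F1. Its magnesium carboxylate is then treated with excess propylmagnesium chloride in THF at rt → 50 °C. Carboxylate-directed nucleophilic aromatic substitution (addition–elimination) at C6' should replace the ortho fluoride, a far better leaving group than the ortho methoxide, by propyl and give acid 12.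

2. Step 11. O-acylation between two doubly ortho-substituted partners may be slow, allowing C-acylation at C5' of ring B or acid-induced loss of the ortho benzyl ether from the acylium ion. Fallback, setting out from 20 and 15 and returning at 22: the coupling is moved to basic, acylium-free conditions. Acid 20 is converted with oxalyl chloride and catalytic DMF in CH2Cl2 into 2,4-bis(benzyloxy)-6-propylbenzoyl chloride F2. Phenol 15 is deprotonated with NaH in THF to sodium 6-(benzyloxy)-3-[(benzyloxy)carbonyl]-2-methoxy-4-propylphenolate F3. Combining the two at 0 °C → rt should give 22 by direct acyl substitution.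

3. Step 3. Hydride instead of aryl migration would give the benzoic acid, since the ring has only one ortho donor and carries fluorine, and 3-chlorobenzoic acid may cleave the MOM acetal. Fallback, setting out from 1 and returning at 5: the oxygen is introduced through a halogen instead of a formyl group. Bromination of 1 with NBS in MeCN, ortho to the hydroxyl (para is blocked), should give 2-bromo-4-fluoro-6-methoxyphenol F4. MOM protection (MOMCl, iPr2NEt) gives 1-bromo-5-fluoro-3-methoxy-2-(methoxymethoxy)benzene F5. Bromine–lithium exchange with n-BuLi in THF at −78 °C gives [5-fluoro-3-methoxy-2-(methoxymethoxy)phenyl]lithium F6, in which lithium is meta to fluorine so that no aryne can form. Trapping with B(OMe)3 gives dimethyl [5-fluoro-3-methoxy-2-(methoxymethoxy)phenyl]boronate F7, and oxidation with H2O2/NaOH should give phenol 5.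

**Further compounds**
F1 | step 5 | 6-fluoro-2-methoxy-3-(methoxymethoxy)-4-(triisopropylsilyloxy)benzoic acid | COCOc1c(OC)c(C(=O)O)c(F)cc1O[Si](C(C)C)(C(C)C)C(C)C
F2 | step 11 | 2,4-bis(benzyloxy)-6-propylbenzoyl chloride | CCCc1cc(OCc2ccccc2)cc(OCc2ccccc2)c1C(Cl)=O
F3 | step 11 | sodium 6-(benzyloxy)-3-[(benzyloxy)carbonyl]-2-methoxy-4-propylphenolate | CCCc1cc(OCc2ccccc2)c([O-])c(OC)c1C(=O)OCc1ccccc1.[Na+]
F4 | step 3 | 2-bromo-4-fluoro-6-methoxyphenol | COc1cc(F)cc(Br)c1O
F5 | step 3 | 1-bromo-5-fluoro-3-methoxy-2-(methoxymethoxy)benzene | COCOc1c(OC)cc(F)cc1Br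
F6 | step 3 | [5-fluoro-3-methoxy-2-(methoxymethoxy)phenyl]lithium | COCOc1c(OC)cc(F)cc1[Li]
F7 | step 3 | dimethyl [5-fluoro-3-methoxy-2-(methoxymethoxy)phenyl]boronate | COCOc1c(OC)cc(F)cc1B(OC)OC
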